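The C3–C7 segment of the target (ring carbons C3–C6 of the 1,2-dioxane plus the exocyclic vinylic carbon C7) is read as a masked 2,4-diethylglutaraldehyde: ring methylene C5 lies between two ethyl-bearing carbons, C4 and C6, each flanked by an aldehyde-level carbon. A catalytic enantioselective inverse-electron-demand hetero-Diels–Alder reaction of 2-ethylacrolein with (Z)-1-ethoxybut-1-ene forms the C4–C5 bond, closes a temporary dihydropyran ring, sets C4 and differentiates C3 (acetal) from C7 (enol ether). Oxygenation at C6 within this ring, an acid-triggered switch of the pyranone to the 1,2-dioxane, olefination at C7 and peroxycarbenium substitution at C3 finish the synthesis.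

Key step: step 2

Numbering used: O1–O2–C3(H)(CH2CO2H)–C4(H)(Et)–C5H2–C6(Et)(alkenyl) for the ring; C7=C8(CH3)–C9H2–C10H(Et)–C11=C12–C13–C14 for the side chain.

Assumption: the (1S,2R)-ligand in step 2 is taken to give (2S,3R)-4; if the opposite sense of induction is found, the mirror-image ligand is used.

Step 1
Reactants: 1 allyl ethyl ether (3-ethoxyprop-1-ene)
Product: 2 (Z)-1-ethoxybut-1-ene
Conditions: s-BuLi, THF, −65 °C; then MeI, −65 °C → rt
Reagents that add atoms: iodomethane, CI
Why: Deprotonation gives the lithium-chelated (Z)-1-ethoxyallyl anion, which is methylated mainly at the γ-carbon to give the (Z)-enol ether (γ-alkylation of a metalated allyl ether, a homoenolate equivalent); no stereocentre is formed and the Z geometry follows from the chelated anion.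

Step 2
Reactants: 2 (Z)-1-ethoxybut-1-ene; 3 2-ethylacrolein (2-methylidenebutanal)
Product: 4 (2S,3R)-2-ethoxy-3,5-diethyl-3,4-dihydro-2H-pyran
Conditions: [CrCl(L)] (5 mol%; L = dianion of (1S,2R)-1-{[3-(1-adamantyl)-2-hydroxy-5-methylbenzylidene]amino}indan-2-ol), 4 Å molecular sieves, neat (2 in excess), rt
Reagents that add atoms: none
Why: The Lewis-acidic trivalent chromium centre binds the aldehyde oxygen of 3 and activates its s-cis 1-oxadiene (O=C7–C6=C5), which reacts with the electron-rich enol ether 2 in a concerted, asynchronous [4+2] cycloaddition that forms the C5–C4 σ-bond and the O–C3 bond in one step. The closest known reaction type is the inverse-electron-demand hetero-Diels–Alder reaction of α,β-unsaturated aldehydes with alkyl enol ethers under chiral chromium Schiff-base catalysis. The dihydropyran ring is closed in a six-membered pericyclic (4π + 2π, suprafacial–suprafacial) mode with the ethoxy group endo. The C4 stereocentre (pyran C3) is controlled by the catalyst, which exposes one face of the bound oxadiene to the endo-oriented enol ether, and the acetal centre (pyran C2) follows stereospecifically from the Z geometry of 2, giving the 2,3-cis (2S,3R) adduct. The step needs regioselectivity (alkoxy carbon to oxygen, enol ether β-carbon to the unsubstituted enal β-carbon C5; secured by the polarity of both partners), endo and facial selectivity (secured by the chiral catalyst) and a geometrically pure enol ether; because C5 carries no substituent, no further diastereomers can form. The resulting ring is temporary: it presents C6=C7 as an enol ether and C3 as an acetal and is dismantled in step 5.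

Step 3
Reactants: 4 (2S,3R)-2-ethoxy-3,5-diethyl-3,4-dihydro-2H-pyran
Product: 5 (5R,6S)-6-ethoxy-3,5-diethyloxan-2-one (both C3 epimers)
Conditions: pyridinium chlorochromate (C5H5NH[CrO3Cl]), NaOAc, 4 Å molecular sieves, CH2Cl2, rt
Reagents that add atoms: pyridinium chlorochromate, [O-][Cr](=O)(=O)Cl.c1cc[nH+]cc1
Why: Hexavalent chromium attacks the nucleophilic β-carbon of the cyclic enol ether and a 1,2-hydride shift from the adjacent O-bearing carbon gives the lactone (chlorochromate oxidation of a cyclic enol ether to a lactone); the new α-centre forms as a mixture that step 4 erases, and the mixed acetal and the C5 ethyl centre are untouched.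

Step 4
Reactants: 5 (5R,6S)-6-ethoxy-3,5-diethyloxan-2-one
Product: 6 (3R,5R,6S)-6-ethoxy-3,5-diethyl-3-hydroperoxyoxan-2-one
Conditions: LiN(iPr)2, THF, −78 °C; O2, −78 °C; AcOH, −78 °C
Reagents that add atoms: dioxygen, O=O
Why: Autoxidation of the lithium lactone enolate (enolate oxygenation to an α-hydroperoxy ester): in the half-chair enolate the C5 ethyl group is pseudo-equatorial and the anomeric ethoxy group pseudo-axial, so O2 enters axially from the opposite face and the quaternary C–O centre (C6 of the target) forms trans to the C5 ethyl group.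

Step 5
Reactants: 6 (3R,5R,6S)-6-ethoxy-3,5-diethyl-3-hydroperoxyoxan-2-one
Product: 8 methyl (3S,4R,6R)-3-ethoxy-4,6-diethyl-1,2-dioxane-6-carboxylate, via dioxane carboxylic acid 7 (not isolated)
Conditions: camphorsulfonic acid (cat.), CH2Cl2, 0 °C; then Me3SiCHN2, MeOH–toluene, 0 °C
Reagents that add atoms: (trimethylsilyl)diazomethane, C[Si](C)(C)C=[N+]=[N-]
Why: Acid ionises the acylal C–O bond (carboxylate as leaving group) and the tertiary hydroperoxide captures the ethoxy-stabilised oxocarbenium ion in a 6-exo transacetalisation, which exchanges the pyranone for the 1,2-dioxane without touching C4 or C6 (the new anomeric centre is thermodynamic, drawn as the axial-ethoxy anomer, and is erased in step 13), and the liberated acid is then methylated by the diazomethane surrogate.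

Step 6
Reactants: 8 methyl (3S,4R,6R)-3-ethoxy-4,6-diethyl-1,2-dioxane-6-carboxylate
Product: 9 (3S,4R,6R)-3-ethoxy-4,6-diethyl-1,2-dioxane-6-carbaldehyde
Conditions: iBu2AlH, CH2Cl2, −78 °C; aqueous work-up
Reagents that add atoms: none
Why: Partial reduction of the methyl ester via an aluminium hemiacetal that is stable at −78 °C and releases the non-enolisable aldehyde on work-up (ester-to-aldehyde reduction with a dialkylaluminium hydride, which should leave the peroxide and the peroxyacetal intact at this temperature).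

Step 7
Reactants: 10 (E)-pent-2-enal
Product: 11 (3R,4E)-hept-4-en-3-ol
Conditions: Et2Zn, (2R)-(+)-3-exo-(dimethylamino)isoborneol (2 mol%), toluene, 0 °C
Reagents that add atoms: diethylzinc, CC[Zn]CC
Why: Amino-alcohol-catalysed enantioselective addition of diethylzinc to the enal, in which the (2R)-ligand directs ethyl transfer to the aldehyde face that gives the (R)-allylic alcohol.

Step 8
Reactants: 11 (3R,4E)-hept-4-en-3-ol; 12 2-methoxypropene
Product: 14 (4R,5E)-4-ethyloct-5-en-2-one, via allyl isopropenyl ether 13 (not isolated)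
Conditions: pyridinium p-toluenesulfonate (cat.), xylene, 130 °C, sealed tube
Reagents that add atoms: none
Why: Acid-catalysed ether exchange gives the allyl isopropenyl ether, whose chair-like [3,3]-sigmatropic rearrangement (Saucy–Marbet variant of the Claisen rearrangement) with the carbinol ethyl group equatorial transfers the C–O stereocentre to the new C–C stereocentre (C10, R) and forms the E alkene.

Step 9
Reactants: 14 (4R,5E)-4-ethyloct-5-en-2-one
Product: 15 (4R,5E)-4-ethyloct-5-en-2-ol (both C2 epimers)
Conditions: NaBH4, MeOH, 0 °C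
Reagents that add atoms: none
Why: Borohydride reduction of the methyl ketone; the new carbinol centre forms as a mixture, which is irrelevant because this carbon becomes sp2 in step 12.

Step 10
Reactants: 15 (4R,5E)-4-ethyloct-5-en-2-ol
Product: 16 5-{[(4R,5E)-4-ethyloct-5-en-2-yl]sulfanyl}-1-phenyl-1H-tetrazole (both epimers at C2 of the chain)
Conditions: 1-phenyl-1H-tetrazole-5-thiol, PPh3, diisopropyl azodicarboxylate, THF, 0 °C → rt
Reagents that add atoms: 1-phenyl-1H-tetrazole-5-thiol, Sc1nnnn1-c1ccccc1
Why: Mitsunobu substitution of the secondary alcohol by the acidic tetrazolethiol (inversion at a centre whose configuration is irrelevant).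

Step 11
Reactants: 16 5-{[(4R,5E)-4-ethyloct-5-en-2-yl]sulfanyl}-1-phenyl-1H-tetrazole
Product: 17 5-{[(4R,5E)-4-ethyloct-5-en-2-yl]sulfonyl}-1-phenyl-1H-tetrazole (both epimers at C2 of the chain)
Conditions: (NH4)6Mo7O24·4H2O (cat.), 30% aqueous H2O2, EtOH, 0 °C → rt
Reagents that add atoms: hydrogen peroxide, OO
Why: Molybdate-catalysed oxidation of the sulfide to the sulfone with hydrogen peroxide, which is faster than epoxidation of the isolated trans-disubstituted alkene.

Step 12
Reactants: 9 (3S,4R,6R)-3-ethoxy-4,6-diethyl-1,2-dioxane-6-carbaldehyde; 17 5-{[(4R,5E)-4-ethyloct-5-en-2-yl]sulfonyl}-1-phenyl-1H-tetrazole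
Product: 18 (3S,4R,6R)-3-ethoxy-4,6-diethyl-6-[(1E,4R,5E)-4-ethyl-2-methylocta-1,5-dien-1-yl]-1,2-dioxane
Conditions: 17 (slight excess), KN(SiMe3)2 (slightly less than 17), DME, −60 °C; then 9, −60 °C → rt; aqueous work-up
Reagents that add atoms: none
Why: Julia–Kocienski olefination: the branched sulfonyl carbanion adds to the non-enolisable aldehyde and Smiles rearrangement followed by anti-elimination of sulfur dioxide and tetrazolate gives the trisubstituted alkene, the E isomer being expected because the bulky quaternary C6 substituent avoids the larger CH2R group of the carbanion in the addition step.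

Step 13
Reactants: 18 (3S,4R,6R)-3-ethoxy-4,6-diethyl-6-[(1E,4R,5E)-4-ethyl-2-methylocta-1,5-dien-1-yl]-1,2-dioxane
Product: 20 2-[(3R,4R,6R)-4,6-diethyl-6-[(1E,4R,5E)-4-ethyl-2-methylocta-1,5-dien-1-yl]-1,2-dioxan-3-yl]acetic acid (target), via trimethylsilyl ester 19 (not isolated)
Conditions: CH2=C(OSiMe3)2, Me3SiOSO2CF3 (cat.), CH2Cl2, −78 °C; pH 7 buffer
Reagents that add atoms: ketene bis(trimethylsilyl) acetal [1,1-bis(trimethylsilyloxy)ethene], C=C(O[Si](C)(C)C)O[Si](C)(C)C
Why: The silyl triflate ionises the peroxyacetal to a six-membered peroxycarbenium ion whose half-chair holds the C4 ethyl and C6 alkenyl groups pseudo-equatorial, and the ketene acetal attacks axially (Lewis-acid-mediated substitution of an alkoxy-1,2-dioxane by a silyl ketene acetal, a Mukaiyama-type addition), which sets C3 as R, cis to both the C4 ethyl and the C6 alkenyl groups, before the silyl ester is hydrolysed on work-up.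

Compound list
1 | allyl ethyl ether (3-ethoxyprop-1-ene) | C=CCOCC | starting material
2 | (Z)-1-ethoxybut-1-ene | CC/C=C\OCC | intermediate
3 | 2-ethylacrolein (2-methylidenebutanal) | CCC(=C)C=O | starting material
4 | (2S,3R)-2-ethoxy-3,5-diethyl-3,4-dihydro-2H-pyran | CCC1=CO[C@H](OCC)[C@H](CC)C1 | intermediate
5 | (5R,6S)-6-ethoxy-3,5-diethyloxan-2-one (both C3 epimers) | CCC1C(=O)O[C@H](OCC)[C@H](CC)C1 | intermediate
6 | (3R,5R,6S)-6-ethoxy-3,5-diethyl-3-hydroperoxyoxan-2-one | CC[C@]1(OO)C(=O)O[C@H](OCC)[C@H](CC)C1 | intermediate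
7 | (3S,4R,6R)-3-ethoxy-4,6-diethyl-1,2-dioxane-6-carboxylic acid (not isolated; axial-ethoxy anomer drawn) | OC(=O)[C@@]1(CC)C[C@@H](CC)[C@@H](OCC)OO1 | intermediate
8 | methyl (3S,4R,6R)-3-ethoxy-4,6-diethyl-1,2-dioxane-6-carboxylate | COC(=O)[C@@]1(CC)C[C@@H](CC)[C@@H](OCC)OO1 | intermediate
9 | (3S,4R,6R)-3-ethoxy-4,6-diethyl-1,2-dioxane-6-carbaldehyde | O=C[C@@]1(CC)C[C@@H](CC)[C@@H](OCC)OO1 | intermediate
10 | (E)-pent-2-enal | CC/C=C/C=O | starting material
11 | (3R,4E)-hept-4-en-3-ol | CC/C=C/[C@H](O)CC | intermediate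
12 | 2-methoxypropene | COC(C)=C | starting material
13 | (3R,4E)-3-(prop-1-en-2-yloxy)hept-4-ene (not isolated) | CC/C=C/[C@H](OC(C)=C)CC | intermediate
14 | (4R,5E)-4-ethyloct-5-en-2-one | CC/C=C/[C@H](CC)CC(C)=O | intermediate
15 | (4R,5E)-4-ethyloct-5-en-2-ol (both C2 epimers) | CC/C=C/[C@H](CC)CC(C)O | intermediate
16 | 5-{[(4R,5E)-4-ethyloct-5-en-2-yl]sulfanyl}-1-phenyl-1H-tetrazole (both epimers at C2 of the chain) | CC/C=C/[C@H](CC)CC(C)Sc1nnnn1-c1ccccc1 | intermediate
17 | 5-{[(4R,5E)-4-ethyloct-5-en-2-yl]sulfonyl}-1-phenyl-1H-tetrazole (both epimers at C2 of the chain) | CC/C=C/[C@H](CC)CC(C)S(=O)(=O)c1nnnn1-c1ccccc1 | intermediate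
18 | (3S,4R,6R)-3-ethoxy-4,6-diethyl-6-[(1E,4R,5E)-4-ethyl-2-methylocta-1,5-dien-1-yl]-1,2-dioxane | CC/C=C/[C@H](CC)C/C(C)=C/[C@@]1(CC)C[C@@H](CC)[C@@H](OCC)OO1 | intermediate
19 | trimethylsilyl 2-[(3R,4R,6R)-4,6-diethyl-6-[(1E,4R,5E)-4-ethyl-2-methylocta-1,5-dien-1-yl]-1,2-dioxan-3-yl]acetate (not isolated) | CC/C=C/[C@H](CC)C/C(C)=C/[C@@]1(CC)C[C@@H](CC)[C@@H](CC(=O)O[Si](C)(C)C)OO1 | intermediate
20 | 2-[(3R,4R,6R)-4,6-diethyl-6-[(1E,4R,5E)-4-ethyl-2-methylocta-1,5-dien-1-yl]-1,2-dioxan-3-yl]acetic acid | CC/C=C/[C@H](CC)C/C(C)=C/[C@@]1(CC)C[C@@H](CC)[C@@H](CC(=O)O)OO1 | target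

Total steps: 13. Longest linear sequence: 8 steps (steps 1–6, 12 and 13); the side chain (steps 7–11) joins at step 12.

Steps most likely to fail

1. Step 2. The 1,2-disubstituted enol ether may add only slowly to the α-branched enal, or the catalyst may discriminate poorly between the two faces or between endo and exo approach. Either would erode the enantiomeric purity on which every later centre depends. Fallback (from 2 and 3, back at 7): 2 and 3 would be combined under achiral Lewis-acid catalysis with Yb(fod)3 to give racemic cis-2-ethoxy-3,5-diethyl-3,4-dihydro-2H-pyran F1. The conditions of step 3 would then give racemic 6-ethoxy-3,5-diethyloxan-2-one F2, and those of step 4 racemic 6-ethoxy-3,5-diethyl-3-hydroperoxyoxan-2-one F3. The acid-mediated ring switch of step 5 would give racemic 3-ethoxy-4,6-diethyl-1,2-dioxane-6-carboxylic acid F4. This acid would be resolved by fractional crystallisation with (S)-1-phenylethylamine, the salt of the (4R,6R) acid being (S)-1-phenylethylammonium (3S,4R,6R)-3-ethoxy-4,6-diethyl-1,2-dioxane-6-carboxylate F5. Acidification of F5 liberates 7, which is methylated to 8 as in the second half of step 5.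

2. Step 12. The addition of the branched sulfonyl carbanion may not distinguish well between its methyl and CH2R groups, giving poor E/Z control, and addition to the neopentyl-type aldehyde may be slow. Fallback (from 15 and 9, back at 18): a Horner–Wittig sequence with a separable intermediate. Alcohol 15 would be converted with MeSO2Cl and Et3N into (4R,5E)-4-ethyloct-5-en-2-yl methanesulfonate F6. Displacement with Ph2P(O)Li (Michaelis–Becker alkylation) would give [(4R,5E)-4-ethyloct-5-en-2-yl]diphenylphosphine oxide F7. Lithiation with n-BuLi in THF at −78 °C and addition to 9 would give diastereomeric β-hydroxy phosphine oxides. From these, (1R,2R,4R,5E)-2-(diphenylphosphoryl)-1-[(3S,4R,6R)-3-ethoxy-4,6-diethyl-1,2-dioxan-6-yl]-4-ethyl-2-methyloct-5-en-1-ol F8 would be separated by chromatography. KH in DMF should then effect stereospecific syn-elimination of diphenylphosphinate from F8 to give 18 as the E isomer only.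

3. Step 13. The silyl triflate may ionise the tertiary, allylic C6–O bond in competition with the acetal, or the ketene acetal may not attack the axial face cleanly. Fallback (from 8, back at 20): the acetic acid unit is installed before the alkene exists, so that no allylic peroxide is exposed to the Lewis acid. Ester 8 would be treated with the same ketene acetal and Me3SiOSO2CF3 to give 2-[(3R,4R,6R)-4,6-diethyl-6-(methoxycarbonyl)-1,2-dioxan-3-yl]acetic acid F9; the ester group at C6 disfavours ionisation there. iBu2AlH at −78 °C, with one extra equivalent for the carboxylic acid, would reduce the methyl ester to 2-[(3R,4R,6R)-4,6-diethyl-6-formyl-1,2-dioxan-3-yl]acetic acid F10. Julia–Kocienski olefination of the potassium carboxylate of F10 with 17 under the conditions of step 12 would then give 20 directly.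

Further compounds
F1 | step 2 | racemic cis-2-ethoxy-3,5-diethyl-3,4-dihydro-2H-pyran | CCC1=CO[C@H](OCC)[C@H](CC)C1.CCC1=CO[C@@H](OCC)[C@@H](CC)C1
F2 | step 2 | racemic 6-ethoxy-3,5-diethyloxan-2-one (5,6-cis; both C3 epimers) | CCC1C(=O)O[C@H](OCC)[C@H](CC)C1.CCC1C(=O)O[C@@H](OCC)[C@@H](CC)C1
F3 | step 2 | racemic 6-ethoxy-3,5-diethyl-3-hydroperoxyoxan-2-one (relative configuration as in 6) | CC[C@]1(OO)C(=O)O[C@H](OCC)[C@H](CC)C1.CC[C@@]1(OO)C(=O)O[C@@H](OCC)[C@@H](CC)C1
F4 | step 2 | racemic 3-ethoxy-4,6-diethyl-1,2-dioxane-6-carboxylic acid (relative configuration as in 7) | OC(=O)[C@@]1(CC)C[C@@H](CC)[C@@H](OCC)OO1.OC(=O)[C@]1(CC)C[C@H](CC)[C@H](OCC)OO1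
F5 | step 2 | (S)-1-phenylethylammonium (3S,4R,6R)-3-ethoxy-4,6-diethyl-1,2-dioxane-6-carboxylate | C[C@H]([NH3+])c1ccccc1.[O-]C(=O)[C@@]1(CC)C[C@@H](CC)[C@@H](OCC)OO1
F6 | step 12 | (4R,5E)-4-ethyloct-5-en-2-yl methanesulfonate (both C2 epimers) | CC/C=C/[C@H](CC)CC(C)OS(C)(=O)=O
F7 | step 12 | [(4R,5E)-4-ethyloct-5-en-2-yl]diphenylphosphine oxide (both C2 epimers) | CC/C=C/[C@H](CC)CC(C)P(=O)(c1ccccc1)c1ccccc1
F8 | step 12 | (1R,2R,4R,5E)-2-(diphenylphosphoryl)-1-[(3S,4R,6R)-3-ethoxy-4,6-diethyl-1,2-dioxan-6-yl]-4-ethyl-2-methyloct-5-en-1-ol | CC/C=C/[C@H](CC)C[C@@](C)(P(=O)(c1ccccc1)c1ccccc1)[C@H](O)[C@@]1(CC)C[C@@H](CC)[C@@H](OCC)OO1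
F9 | step 13 | 2-[(3R,4R,6R)-4,6-diethyl-6-(methoxycarbonyl)-1,2-dioxan-3-yl]acetic acid | COC(=O)[C@@]1(CC)C[C@@H](CC)[C@@H](CC(=O)O)OO1
F10 | step 13 | 2-[(3R,4R,6R)-4,6-diethyl-6-formyl-1,2-dioxan-3-yl]acetic acid | O=C[C@@]1(CC)C[C@@H](CC)[C@@H](CC(=O)O)OO1
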